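**Retrosynthetic overview**
1. Target 12 comes from anti, 5-exo-dig iodolactonization of enynoic acid 11. The butenolide is the only ring formed, it is formed last, and the anti addition fixes the (E)-iodomethylidene.
2. Acid 11 comes from enynal 10 by Pinnick oxidation. Enynal 10 comes from the dearomatizing ring-opening of the 2-furylcarbene released from sulfonylhydrazone 8: furan C3=C4 becomes the cis-locked alkene, C2 plus the carbene carbon become the alkyne, and C5–O becomes the carbonyl.
3. Hydrazone 8 comes from alcohol 5 by bromine-directed C2 lithiation, formylation and condensation.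
4. Alcohol 5 comes from 3,4-dibromofuran 1 and butanal 2: mono bromine–lithium exchange breaks the symmetry, and a catalytic enantioselective aryl transfer sets the (R)-carbinol.
5. Ring order: the purchased furan ring is opened in step 3; no ring exists again until the final lactonization.

Assumption: the SMILES is read as (1R) at the carbinol and (5E) at the exocyclic alkene (iodine on the side of C4–Br, trans to the ring oxygen); 1 and 2 are purchased.

**Route**

Step 1
Reactants: 1 3,4-dibromofuran; 2 butanal
Product: 5 (1R)-1-(4-bromofuran-3-yl)butan-1-ol, via 3-bromo-4-lithiofuran 3 (not isolated), via (4-bromofuran-3-yl)titanium triisopropoxide 4 (not isolated)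
Conditions: n-BuLi (1.0 equiv), Et2O, −78 °C; ClTi(OiPr)3 (1.1 equiv), −78 °C, LiCl filtered off; then 2, (4R,5R)-2,2-dimethyl-α,α,α′,α′-tetraphenyl-1,3-dioxolane-4,5-dimethanol (20 mol %), Ti(OiPr)4 (20 mol %), toluene, −78 → −20 °C; aq. NH4Cl
Reagents that add atoms: none
Why: Mono bromine–lithium exchange of the symmetric dibromide is clean at −78 °C, transmetalation gives a mild aryl reagent of tetravalent titanium, and the titanium diolate formed in situ from the (4R,5R)-diol and Ti(OiPr)4 (TADDOLate-catalysed enantioselective aryl transfer to an aldehyde) is expected, from the Si-face preference of this catalyst class, to deliver the furyl group to the Si face of butanal, which is the (R)-carbinol.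

Step 2
Reactants: 5 (1R)-1-(4-bromofuran-3-yl)butan-1-ol
Product: 8 N'-[(E)-{3-bromo-4-[(1R)-1-hydroxybutyl]furan-2-yl}methylidene]-2,4,6-tri(propan-2-yl)benzenesulfonohydrazide, via lithium (1R)-1-(4-bromo-5-lithiofuran-3-yl)butan-1-olate 6 (not isolated), via 3-bromo-4-[(1R)-1-hydroxybutyl]furan-2-carbaldehyde 7 (not isolated)
Conditions: LiN(iPr)2 (2.3 equiv), THF, −78 °C; DMF (3 equiv), −78 → 0 °C; dilute aq. HCl to pH 4; 2,4,6-tri(propan-2-yl)benzenesulfonohydrazide (1.1 equiv), MeOH, 0 °C → rt
Reagents that add atoms: N,N-dimethylformamide, CN(C)C=O; 2,4,6-tri(propan-2-yl)benzenesulfonohydrazide, CC(C)c1cc(C(C)C)c(S(=O)(=O)NN)c(C(C)C)c1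
Why: After O-deprotonation, only the furan C–H flanked by the ring oxygen and the C–Br bond is acidic enough for the amide base (halogen-directed α-lithiation, as with 3-bromofuran), so formylation occurs next to bromine and the aldehyde condenses in the same flask to the crystalline sulfonylhydrazone, leaving the stereocenter untouched.

Step 3
Reactants: 8 N'-[(E)-{3-bromo-4-[(1R)-1-hydroxybutyl]furan-2-yl}methylidene]-2,4,6-tri(propan-2-yl)benzenesulfonohydrazide
Product: 11 (2E)-3-bromo-2-[(1R)-1-hydroxybutyl]pent-2-en-4-ynoic acid, via 3-bromo-2-(diazomethyl)-4-[(1R)-1-hydroxybutyl]furan 9 (not isolated), via (2E)-3-bromo-2-[(1R)-1-hydroxybutyl]pent-2-en-4-ynal 10 (not isolated)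
Conditions: NaH (1.05 equiv), THF, 0 °C, then 45–55 °C, dark; cold filtration through Celite (Et2O); NaClO2, NaH2PO4, 2-methylbut-2-ene, t-BuOH/H2O, 0 °C
Reagents that add atoms: sodium chlorite, [Na+].[O-]Cl=O
Why: Aprotic Bamford–Stevens fragmentation of the hindered sulfonylhydrazone salt gives the 2-furyldiazomethane, which loses N2 and opens as the 2-furylcarbene by cleavage of the O–C2 bond (dearomatizing ring-opening) to the enynal in which the former furan C3=C4 bond holds formyl and ethynyl cis, and immediate Pinnick oxidation converts this labile β-bromo enal into the acid without touching the alkene geometry or the carbinol.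

Step 4
Reactants: 11 (2E)-3-bromo-2-[(1R)-1-hydroxybutyl]pent-2-en-4-ynoic acid
Product: 12 (5E)-4-bromo-3-[(1R)-1-hydroxybutyl]-5-(iodomethylidene)furan-2(5H)-one
Conditions: N-iodosuccinimide (1.2 equiv), KHCO3 (0.2 equiv), MeCN, 0 °C, dark
Reagents that add atoms: N-iodosuccinimide, O=C1CCC(=O)N1I
Why: Iodonium activation of the terminal alkyne followed by Markovnikov 5-exo-dig attack of the cis carboxyl group (iodolactonization) is an anti addition, so ring oxygen and iodine end up trans across the new exocyclic double bond, which places iodine syn to C4–Br as in the (E)-target, and the carbinol center is not involved.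

**Compound list**
1 | 3,4-dibromofuran | Brc1cocc1Br | starting material
2 | butanal | CCCC=O | starting material
3 | 3-bromo-4-lithiofuran | [Li]c1cocc1Br | intermediate
4 | (4-bromofuran-3-yl)titanium triisopropoxide | CC(C)O[Ti](OC(C)C)(OC(C)C)c1cocc1Br | intermediate
5 | (1R)-1-(4-bromofuran-3-yl)butan-1-ol | CCC[C@@H](O)c1cocc1Br | intermediate
6 | lithium (1R)-1-(4-bromo-5-lithiofuran-3-yl)butan-1-olate | CCC[C@@H](O[Li])c1coc([Li])c1Br | intermediate
7 | 3-bromo-4-[(1R)-1-hydroxybutyl]furan-2-carbaldehyde | CCC[C@@H](O)c1coc(C=O)c1Br | intermediate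
8 | N'-[(E)-{3-bromo-4-[(1R)-1-hydroxybutyl]furan-2-yl}methylidene]-2,4,6-tri(propan-2-yl)benzenesulfonohydrazide | CCC[C@@H](O)c1coc(/C=N/NS(=O)(=O)c2c(C(C)C)cc(C(C)C)cc2C(C)C)c1Br | intermediate
9 | 3-bromo-2-(diazomethyl)-4-[(1R)-1-hydroxybutyl]furan | CCC[C@@H](O)c1coc(C=[N+]=[N-])c1Br | intermediate
10 | (2E)-3-bromo-2-[(1R)-1-hydroxybutyl]pent-2-en-4-ynal (formyl cis to ethynyl) | CCC[C@@H](O)/C(C=O)=C(\Br)C#C | intermediate
11 | (2E)-3-bromo-2-[(1R)-1-hydroxybutyl]pent-2-en-4-ynoic acid (carboxyl cis to ethynyl) | CCC[C@@H](O)/C(C(=O)O)=C(\Br)C#C | intermediate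
12 | (5E)-4-bromo-3-[(1R)-1-hydroxybutyl]-5-(iodomethylidene)furan-2(5H)-one | CCC[C@@H](O)C1=C(Br)/C(=C\I)OC1=O | target

**Step count and risks**
Total step count: 4 (isolated products 5, 8, 11, 12). Longest linear sequence: 4 steps from 1.

The three steps most likely to fail, in route order (step 3 is the riskiest):

Step 1 (the enantioselectivity of the aryl transfer is sensitive to residual lithium salts and to the ortho bromine; the sense of induction should be confirmed on 5 by Mosher ester analysis). The fallback sets out from 1, by way of 3, and comes back at 5. Lithio compound 3 is acylated with N-methoxy-N-methylbutanamide to give 1-(4-bromofuran-3-yl)butan-1-one F1. This ketone is reduced with BH3·SMe2 and 10 mol % (S)-1-methyl-3,3-diphenyltetrahydro-1H,3H-pyrrolo[1,2-c][1,3,2]oxazaborole (Corey–Bakshi–Shibata reduction), with the furyl group acting as the large substituent, to give (R)-5.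

Step 3 (the diazo compound must form below the temperature at which the cis β-bromo enynal isomerizes or adds sulfinate; 10 is the most fragile compound of the route). The fallback sets out from 5 and comes back at 11, replacing carbene ring-opening by a silicon-directed photooxygenation. Et2SiH2 with [Ir(cod)OMe]2 (0.1 mol %) gives [(1R)-1-(4-bromofuran-3-yl)butoxy]diethylsilane F2. The same monovalent iridium precursor with 3,4,7,8-tetramethyl-1,10-phenanthroline and norbornene (THF, 80 °C) closes F2 by hydroxyl-directed C–H silylation at the only free neighbouring position (furan C5) to the fused (R)-oxasilole in which SiEt2 bridges the carbinol oxygen and furan C5 F3. Sensitized photooxygenation (O2, 5,10,15,20-tetraphenylporphyrin, CH2Cl2, −78 °C, visible light) adds singlet oxygen across C2/C5, silicon shifts from carbon to peroxide oxygen so that the silylated carbon becomes the lactone carbonyl, and dilute acid releases 4-bromo-5-hydroxy-3-[(1R)-1-hydroxybutyl]furan-2(5H)-one F4. The open aldehyde form of F4 is homologated with dimethyl (1-diazo-2-oxopropyl)phosphonate, K2CO3 and MeOH (Seyferth–Gilbert homologation) to the alkyne 11.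

Step 4 (6-endo closure to the 5-iodo-2-pyranone, or light- or iodide-induced drift of the strained (E)-vinyl iodide to the (Z)-isomer). The fallback sets out from 11 and comes back at 12. Hg(OAc)2 (1.0 equiv, CH2Cl2, 0 °C) effects a strictly Markovnikov anti oxymercuration to {(E)-[3-bromo-4-[(1R)-1-hydroxybutyl]-5-oxofuran-2(5H)-ylidene]methyl}mercury acetate F5. Iodine (1.0 equiv, 0 °C, dark) then replaces divalent mercury with retention of the alkene geometry to give 12.

Further compounds
F1 | step 1 | 1-(4-bromofuran-3-yl)butan-1-one | CCCC(=O)c1cocc1Br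
F2 | step 3 | [(1R)-1-(4-bromofuran-3-yl)butoxy]diethylsilane | CCC[C@@H](O[SiH](CC)CC)c1cocc1Br
F3 | step 3 | (R)-oxasilole fused to the furan, SiEt2 bridging the carbinol oxygen and furan C5, bromine on the adjacent furan carbon, propyl on the carbinol carbon | CCC[C@H]1O[Si](CC)(CC)c2occ(Br)c21
F4 | step 3 | 4-bromo-5-hydroxy-3-[(1R)-1-hydroxybutyl]furan-2(5H)-one (both C5 epimers) | CCC[C@@H](O)C1=C(Br)C(O)OC1=O
F5 | step 4 | {(E)-[3-bromo-4-[(1R)-1-hydroxybutyl]-5-oxofuran-2(5H)-ylidene]methyl}mercury acetate | CCC[C@@H](O)C1=C(Br)/C(=C\[Hg]OC(C)=O)OC1=O
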